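A direct plan would treat rings A and B as two different building blocks and use a pyranone as template: a ring-A boronic acid A1 would be added with a chiral Rh catalyst to a daphnetin-derived coumarin to give chromanone A2 (C1).
C2 would follow by anti alkylation of the lactone enolate. The lactone would be opened, two aryl Grignard additions would give a 1,4-diketone, and C3=C4 would be closed last by aldol condensation of the formyl diketone A3.
Weak point 1: turning an aldehyde into the boronic acid A1 (two etherifications, Dakin oxidation, triflation, borylation, pinacol cleavage) would spend six steps without any gain in complexity.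
Weak point 2: the late exchange of six benzyl ethers for six acetates, and the detour bromide → vinyl → aldehyde, would cost four steps on the most precious material only to reach A3.
Weak point 3: C2 would be set early and then carried, as an increasingly acidic α-keto CH of the less stable cis series, through Grignard reagent, Lewis acid, Pd at 100 °C, enolisation, dehydration and a six-fold enzymatic deacetylation. The cis relation would rest on survival, not on control.

Feature used: C1 carries two constitutionally identical 2-methoxy-3,4-dioxygenated phenyl rings (ring B is one of them, tied back from its only free ortho carbon C4a through C4). C1–H is doubly benzylic, and H1 and H2 are cis, as if one hydrogen had moved from C1 to C2.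
Cuts: C1–C2 together with C2–H (carbene C–H insertion, key step); C3=C4 (aldol condensation); C4–C4a (formylation); both C1–aryl bonds (formaldehyde + two arenes); C2–C3 (enolate dimerisation to a symmetric 1,4-diketone).
Ring order: rings A and B are joined through C1 at the outset as a symmetric diarylmethane. Ring B becomes distinct only on formylation, the carbocycle closes at C1–C2, and no heterocyclic template is built or opened.
Why the weak steps vanish: no aryl-metal reagent is needed, and the aldehyde is put directly on an early, cheap intermediate. One protecting-group set is carried throughout, and both stereocentres arise together in the neutral ring closure, one step before the end.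

Key step: step 8

Assumption: the SMILES is read as (1S,2S), i.e. H1/H2 cis (C1 aryl and C2 aroyl on the same face), with the fused-ring methoxy at C8, peri to C1. Dihydronaphthalene numbering is used; ring A is the pendant aryl and ring B the fused arene.

Step 1
Reactants: 1 3-methoxycatechol
Product: 2 4-methoxy-2,2-dimethyl-1,3-benzodioxole
Conditions: 2,2-dimethoxypropane, p-TsOH (cat.), toluene, reflux, MeOH removed (4 Å MS)
Reagents that add atoms: 2,2-dimethoxypropane, COC(C)(C)OC
Why: Acid-catalysed transketalisation (acetonide formation) closes the five-membered benzodioxole once methanol is removed, and it masks the catechol with a group that is inert to base, carbenes and POCl3 and holds both oxygen lone pairs in conjugation with the ring.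

Step 2
Reactants: 2 4-methoxy-2,2-dimethyl-1,3-benzodioxole (two equivalents react, used in excess)
Product: 3 bis(4-methoxy-2,2-dimethyl-1,3-benzodioxol-5-yl)methane
Conditions: (CH2O)n (limiting), p-TsOH (cat.), AcOH, 40 °C; excess 2 recovered
Reagents that add atoms: paraformaldehyde (reacts as formaldehyde), C=O
Why: Baeyer-type condensation (two Friedel–Crafts alkylations through the benzylic cation) should take place at C5, para to the dioxole O1 and ortho to OMe, which is the site at which 4-methoxy-1,3-benzodioxoles are known to be formylated because the positions next to the strained five-membered ring are deactivated, and the excess of 2 holds back oligomers, so that both aryl–C1 bonds of the target arise at once.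

Step 3
Reactants: 3 bis(4-methoxy-2,2-dimethyl-1,3-benzodioxol-5-yl)methane
Product: 5 7-methoxy-6-[(4-methoxy-2,2-dimethyl-1,3-benzodioxol-5-yl)methyl]-2,2-dimethyl-1,3-benzodioxole-5-carbaldehyde, via aryl iminium chloride 4 (not isolated)
Conditions: POCl3 (limiting), DMF, ClCH2CH2Cl, 0 to 70 °C; then ice-water; unreacted 3 recovered
Reagents that add atoms: N,N-dimethylformamide, CN(C)C=O (formyl carbon); water, O (aldehyde oxygen)
Why: Vilsmeier–Haack formylation should go to C6, para to the dioxole O3, as in other 5-alkyl-1,3-benzodioxoles, because the OMe group, now flanked on both sides, is twisted out of conjugation and no longer activates C7, while the identity of the two rings makes either attack give 5, and the limiting reagent together with the positive charge of 4 holds back a second formylation.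

Step 4
Reactants: 6 1-[4-(benzyloxy)phenyl]ethanone (two equivalents)
Product: 8 1,4-bis[4-(benzyloxy)phenyl]butane-1,4-dione, via lithium enolate 7 (not isolated)
Conditions: LDA, THF, −78 °C; CuCl2, DMF, −78 °C to rt
Reagents that add atoms: none
Why: Oxidative dimerisation of the ketone enolate with Cu(II) (single-electron oxidation and α,α′-coupling) gives the symmetric 1,4-diketone, which holds C2, C3 and both aroyl groups.

Step 5
Reactants: 8 1,4-bis[4-(benzyloxy)phenyl]butane-1,4-dione; 5 the ring-B aldehyde of step 3
Product: 10 aldol adduct 1,4-bis[4-(benzyloxy)phenyl]-2-[hydroxy(aryl)methyl]butane-1,4-dione (aryl = ring B of 5; racemic diastereomer mixture), via lithium monoenolate 9 (not isolated)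
Conditions: 8 (slight excess), LDA, THF, −78 °C; then 5; AcOH quench at −78 °C
Reagents that add atoms: none
Why: Directed aldol addition of a preformed lithium enolate to a non-enolisable aldehyde forms C3–C4, the two CH2 groups of 8 being equivalent and the new stereocentres being erased in step 6.

Step 6
Reactants: 10 aldol adduct
Product: 12 (2E)-1,4-bis[4-(benzyloxy)phenyl]-2-(arylmethylidene)butane-1,4-dione (aryl = ring B of 5; ring B cis to C2H2), via mesylate 11 (not isolated)
Conditions: MsCl, Et3N, CH2Cl2, 0 °C; then DBU, 0 °C to rt
Reagents that add atoms: none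
Why: Mesylation and E1cB elimination give the conjugated enone under equilibrating conditions as the more stable (E) isomer, in which ring B is trans to the C3 aroyl group and hence cis to C2H2, the geometry that the ring closure needs.

Step 7
Reactants: 12 (E)-arylidene 1,4-diketone
Product: 13 (E)-1,4-bis[4-(benzyloxy)phenyl]-2-diazo-3-(arylmethylidene)butane-1,4-dione (aryl = ring B of 5)
Conditions: p-ABSA, DBU, MeCN/CH2Cl2, 0 °C, dark; short SiO2 plug, used at once
Reagents that add atoms: 4-acetamidobenzenesulfonyl azide, CC(=O)Nc1ccc(cc1)S(=O)(=O)N=[N+]=[N-]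
Why: Regitz diazo transfer works on a CH2 group that is activated by an aroyl and an alkenyl group, as in the usual preparation of alkenyl diazo carbonyl compounds from β,γ-unsaturated ones, and ring B cis to C2 should slow the 1,5-cyclisation of 13 to a pyrazole.

Step 8
Reactants: 13 alkenyl diazo diketone
Product: 15 (1S,2S)-3′,4′:6,7-bis(acetonide) bis(benzyl ether) of the target (C1 aryl and C2 aroyl cis), via rhodium carbene 14 (not isolated)
Conditions: enantiopure Rh2(PTTL)4 (2 mol %), 4 Å MS, PhCF3/CH2Cl2, −20 °C to rt, slow addition of 13
Reagents that add atoms: none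
Why: Proposed new method: Rh(II) takes N2 from 13 to give the acyl(alkenyl)carbene 14, in which the (Z)-C3=C4 bond and the C4a=C8a bond of ring B hold the doubly benzylic, strongly hydridic C1H2 group next to C2, so that a C1–H bond adds to the empty carbene orbital in one three-centre event that forms C1–C2 and C2–H together; the closest known reaction type is the intramolecular Rh(II)-carbene insertion into benzylic C–H bonds, known in enantioselective and cis-selective form for aryldiazoacetates (cis-2-aryl-2,3-dihydrobenzofuran-3-carboxylates) and in the 1,6 mode for isochromans, but not for an alkenyl diazo ketone and a diarylmethane. The carbocycle closes in the 1,6 mode (six-membered ring, four sp2 atoms in the tether), and no C–H bond is placed for the usual 1,5 mode. Relative configuration: at the transition state Rh and the C2 aroyl group stand on opposite faces of the nascent ring and ring A on C1 turns away from the bulky Rh2L4 wall, that is to the aroyl face, so H1 and H2 should end cis, the kinetic and less stable relation that is required; should hydride shift run ahead, the o-quinodimethane so formed (ring A and aroyl both outside) would close by disrotation to the same cis isomer. Absolute configuration: the chiral carboxylate pocket decides which enantiotopic C1–H and which carbene face react, both antipodes of the catalyst are available, and the one that gives (1S,2S) is kept after a first assignment. Chemoselectivity is needed against pyrazole formation, carbene dimerisation and attack on arenes or OCH2Ph groups, and it is secured by proximity, by the hydridic character of a C–H flanked by two trioxygenated rings, by ring B cis to C2 and by slow addition. The medium is neutral and aprotic, so the new, epimerisable C2–H is not touched.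

Step 9
Reactants: 15 protected target
Product: 16 [(1S,2S)-1-(3,4-dihydroxy-2-methoxyphenyl)-6,7-dihydroxy-8-methoxy-1,2-dihydronaphthalene-2,3-diyl]bis[(4-hydroxyphenyl)methanone]
Conditions: BCl3, C6HMe5, CH2Cl2, −78 to −40 °C; THF/pH 7 phosphate buffer added at −78 °C, N2
Reagents that add atoms: none
Why: Lewis-acid cleavage of the two aryl benzyl ethers and the two catechol ketals with a non-basic cation scavenger runs through benzyl and 2-aryloxyprop-2-yl cations at a temperature at which aryl methyl ethers persist and at which, without base or protic acid, C2 is not enolised, and the cold buffered quench keeps it so.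

Compound list
1 | 3-methoxycatechol | COc1cccc(O)c1O | starting material
2 | 4-methoxy-2,2-dimethyl-1,3-benzodioxole | COc1cccc2OC(C)(C)Oc12 | intermediate
3 | bis(4-methoxy-2,2-dimethyl-1,3-benzodioxol-5-yl)methane | COc1c(Cc2ccc3OC(C)(C)Oc3c2OC)ccc2OC(C)(C)Oc12 | intermediate
4 | aryl iminium chloride (N,N-dimethyliminium salt of 5) | C[N+](C)=Cc1cc2OC(C)(C)Oc2c(OC)c1Cc1ccc2OC(C)(C)Oc2c1OC.[Cl-] | intermediate
5 | 7-methoxy-6-[(4-methoxy-2,2-dimethyl-1,3-benzodioxol-5-yl)methyl]-2,2-dimethyl-1,3-benzodioxole-5-carbaldehyde | O=Cc1cc2OC(C)(C)Oc2c(OC)c1Cc1ccc2OC(C)(C)Oc2c1OC | intermediate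
6 | 1-[4-(benzyloxy)phenyl]ethanone | CC(=O)c1ccc(OCc2ccccc2)cc1 | starting material
7 | lithium enolate of 6 | [Li+].[O-]C(=C)c1ccc(OCc2ccccc2)cc1 | intermediate
8 | 1,4-bis[4-(benzyloxy)phenyl]butane-1,4-dione | O=C(CCC(=O)c1ccc(OCc2ccccc2)cc1)c1ccc(OCc2ccccc2)cc1 | intermediate
9 | lithium monoenolate of 8 | [Li+].[O-]C(=CCC(=O)c1ccc(OCc2ccccc2)cc1)c1ccc(OCc2ccccc2)cc1 | intermediate
10 | aldol adduct (racemic diastereomer mixture) | OC(C(CC(=O)c1ccc(OCc2ccccc2)cc1)C(=O)c1ccc(OCc2ccccc2)cc1)c1cc2OC(C)(C)Oc2c(OC)c1Cc1ccc2OC(C)(C)Oc2c1OC | intermediate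
11 | mesylate of 10 | CS(=O)(=O)OC(C(CC(=O)c1ccc(OCc2ccccc2)cc1)C(=O)c1ccc(OCc2ccccc2)cc1)c1cc2OC(C)(C)Oc2c(OC)c1Cc1ccc2OC(C)(C)Oc2c1OC | intermediate
12 | (E)-arylidene 1,4-diketone | O=C(C/C(C(=O)c1ccc(OCc2ccccc2)cc1)=C\c1cc2OC(C)(C)Oc2c(OC)c1Cc1ccc2OC(C)(C)Oc2c1OC)c1ccc(OCc2ccccc2)cc1 | intermediate
13 | (E)-alkenyl diazo diketone | O=C(C(=[N+]=[N-])/C(C(=O)c1ccc(OCc2ccccc2)cc1)=C\c1cc2OC(C)(C)Oc2c(OC)c1Cc1ccc2OC(C)(C)Oc2c1OC)c1ccc(OCc2ccccc2)cc1 | intermediate
14 | rhodium carbene from 13 (Rh2L4 drawn as Rh) | O=C(C(=[Rh])/C(C(=O)c1ccc(OCc2ccccc2)cc1)=C\c1cc2OC(C)(C)Oc2c(OC)c1Cc1ccc2OC(C)(C)Oc2c1OC)c1ccc(OCc2ccccc2)cc1 | intermediate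
15 | (1S,2S)-bis(acetonide) bis(benzyl ether) of the target | COc1c([C@H]2c3c(cc4OC(C)(C)Oc4c3OC)C=C(C(=O)c3ccc(OCc4ccccc4)cc3)[C@H]2C(=O)c2ccc(OCc3ccccc3)cc2)ccc2OC(C)(C)Oc12 | intermediate
16 | [(1S,2S)-1-(3,4-dihydroxy-2-methoxyphenyl)-6,7-dihydroxy-8-methoxy-1,2-dihydronaphthalene-2,3-diyl]bis[(4-hydroxyphenyl)methanone] | COc1c([C@H]2c3c(cc(O)c(O)c3OC)C=C(C(=O)c3ccc(O)cc3)[C@H]2C(=O)c2ccc(O)cc2)ccc(O)c1O | target

Total step count: 9. Longest linear sequence: 8 (steps 1, 2, 3, 5, 6, 7, 8, 9).

Steps most likely to fail

Step 8 (Proposed new method).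
- What may go wrong: hydride transfer from the very electron-rich C1–H may run ahead of C–C bond formation. The catalyst would then leave, and the ring would close from a catalyst-free o-quinodimethane without enantiocontrol, although still cis. Slow carbene formation at the crowded diazo carbon would also lower the efficiency.
- Fallback: catalyst control is given up for resolution. Setting out from 13, decomposition with achiral Rh2(OAc)4 would give the cis racemate, that is 15 together with its mirror image, the (1R,2R)-bis(acetonide) bis(benzyl ether) F1. Preparative chromatography on a polysaccharide chiral stationary phase with a neutral eluent comes back to the route at 15.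

Step 7.
- What may go wrong: under DBU the C3=C4 double bond may migrate into conjugation with both ketones before the azide is attacked, or the diazo compound may cyclise during its formation.
- Fallback: a base-free entry to the C=N bond by the Forster reaction. Setting out from 12, nitrosation of C2H2 with isoamyl nitrite/HCl would give the 2-(hydroxyimino) diketone F2, which has no C2–H left to shift. Chloramine would convert it into the diazo compound, coming back to the route at 13.

Step 9.
- What may go wrong: ketal cleavage may be too slow at the temperature that keeps C2 safe, and warming would bring epimerisation to the trans series or loss of the flanked methyl ethers.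
- Fallback: the protecting groups are changed at the last achiral stage.
  - Setting out from 12, BCl3/C6HMe5 (temperature no longer critical) would give the hexaphenol arylidene diketone F3.
  - TBSCl/imidazole would give the hexakis(TBS) ether F4.
  - Diazo transfer would give the silylated diazo diketone F5.
  - The Rh-catalysed insertion would give the hexakis(TBS) derivative F6 of the target.
  - Pyridine-buffered HF·pyridine in THF at 0 °C comes back to the route at 16.

Further compounds
F1 | step 8 | (1R,2R)-enantiomer of 15 | COc1c([C@@H]2c3c(cc4OC(C)(C)Oc4c3OC)C=C(C(=O)c3ccc(OCc4ccccc4)cc3)[C@@H]2C(=O)c2ccc(OCc3ccccc3)cc2)ccc2OC(C)(C)Oc12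
F2 | step 7 | 2-(hydroxyimino) derivative of 12 | O=C(C(=NO)/C(C(=O)c1ccc(OCc2ccccc2)cc1)=C\c1cc2OC(C)(C)Oc2c(OC)c1Cc1ccc2OC(C)(C)Oc2c1OC)c1ccc(OCc2ccccc2)cc1
F3 | step 9 | hexaphenol (E)-arylidene diketone | O=C(C/C(C(=O)c1ccc(O)cc1)=C\c1cc(O)c(O)c(OC)c1Cc1ccc(O)c(O)c1OC)c1ccc(O)cc1
F4 | step 9 | hexakis(TBS) ether of F3 | O=C(C/C(C(=O)c1ccc(O[Si](C)(C)C(C)(C)C)cc1)=C\c1cc(O[Si](C)(C)C(C)(C)C)c(O[Si](C)(C)C(C)(C)C)c(OC)c1Cc1ccc(O[Si](C)(C)C(C)(C)C)c(O[Si](C)(C)C(C)(C)C)c1OC)c1ccc(O[Si](C)(C)C(C)(C)C)cc1
F5 | step 9 | 2-diazo derivative of F4 | O=C(C(=[N+]=[N-])/C(C(=O)c1ccc(O[Si](C)(C)C(C)(C)C)cc1)=C\c1cc(O[Si](C)(C)C(C)(C)C)c(O[Si](C)(C)C(C)(C)C)c(OC)c1Cc1ccc(O[Si](C)(C)C(C)(C)C)c(O[Si](C)(C)C(C)(C)C)c1OC)c1ccc(O[Si](C)(C)C(C)(C)C)cc1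
F6 | step 9 | (1S,2S)-hexakis(TBS) derivative of the target | COc1c([C@H]2c3c(cc(O[Si](C)(C)C(C)(C)C)c(O[Si](C)(C)C(C)(C)C)c3OC)C=C(C(=O)c3ccc(O[Si](C)(C)C(C)(C)C)cc3)[C@H]2C(=O)c2ccc(O[Si](C)(C)C(C)(C)C)cc2)ccc(O[Si](C)(C)C(C)(C)C)c1O[Si](C)(C)C(C)(C)C
A1 | direct plan | [3,4-bis(benzyloxy)-2-methoxyphenyl]boronic acid | COc1c(B(O)O)ccc(OCc2ccccc2)c1OCc1ccccc1
A2 | direct plan | (4S)-7-(benzyloxy)-4-[3,4-bis(benzyloxy)-2-methoxyphenyl]-8-hydroxychroman-2-one | COc1c([C@@H]2CC(=O)Oc3c(O)c(OCc4ccccc4)ccc32)ccc(OCc2ccccc2)c1OCc1ccccc1
A3 | direct plan | hexaacetate formyl 1,4-diketone | COc1c([C@H]([C@@H](CC(=O)c2ccc(OC(C)=O)cc2)C(=O)c2ccc(OC(C)=O)cc2)c2c(OC)c(OC(C)=O)c(OC(C)=O)cc2C=O)ccc(OC(C)=O)c1OC(C)=O
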